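**Retrosynthetic overview**
1. Target 16 ⇒ acetylation of diol 15 ⇒ B-alkyl Suzuki coupling of vinyl carbinol 12 with bromobutenolide 13; the butenolide ring arrives intact.
2. 12 ⇒ spiro-epoxide 11 ⇒ 9-methylidene 10 ⇒ ketone 9; C9 is set by α-face epoxidation, C8 by enolate methylation, C6 by reduction of dione 7.
3. 7 ⇒ dione-aldehyde 4 by an enantiotopic-group-selective intramolecular diazoalkane–ketone ring expansion (1,2-shift of C10), which sets C10.
4. 4 ⇒ 2-methylcyclopentane-1,3-dione 1 + 2,2-dimethylpent-4-enal 2 (allylic C–H alkylation, then hydrogenation).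
5. Ring order: the five-membered dione is bought; ring A closes while the dione expands to ring B in one step; the lactone ring is attached last.

Assumption: decalin carbons carry labdane numbers (C1–C10 ring, C11/C12 chain, C13–C16 butenolide); α is the face opposite the C10 methyl.
Assumption: 3-bromofuran-2(5H)-one (13) is taken as a catalogue compound.
Assumption: in step 3 the ligand enantiomer that activates the pro-R carbonyl of 4 is used; if the first one tried gives ent-7, its antipode is used.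

Step 1
Reactants: 1 2-methylcyclopentane-1,3-dione; 2 2,2-dimethylpent-4-enal
Product: 3 (E)-2,2-dimethyl-5-(1-methyl-2,5-dioxocyclopentyl)pent-3-enal
Conditions: Pd(OAc)2 (10 mol%), 1,2-bis(phenylsulfinyl)ethane (10 mol%), 2,6-dimethylbenzoquinone (1.5 equiv), dioxane/DMSO 4:1, 45 °C
Reagents that add atoms: none
Why: Pd(II)/sulfoxide allylic C–H alkylation (oxidative Tsuji–Trost type): the only allylic C–H of 2 gives a π-allyl-Pd that the acidic dione attacks at the unhindered terminus (the other is neopentylic), giving the linear E product and a quaternary carbon that is not yet stereogenic.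

Step 2
Reactants: 3 (E)-2,2-dimethyl-5-(1-methyl-2,5-dioxocyclopentyl)pent-3-enal
Product: 4 2,2-dimethyl-5-(1-methyl-2,5-dioxocyclopentyl)pentanal
Conditions: H2 (1 atm), 5% Pd/C, EtOAc, 23 °C
Reagents that add atoms: none
Why: Heterogeneous catalytic hydrogenation reduces only the disubstituted C=C; the α-quaternary aldehyde and the hindered ketones survive at 1 atm.

Step 3
Reactants: 4 2,2-dimethyl-5-(1-methyl-2,5-dioxocyclopentyl)pentanal
Product: 7 (5S,10S)-4,4,10-trimethyl-trans-decalin-6,9-dione, via N-silyl hydrazone 5 (not isolated), via diazoalkane 6 (not isolated)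
Conditions: TBSNHNHTBS, Sc(OTf)3 (0.01 mol%), 23 °C, then vacuum; PhIF2, 2-chloropyridine, CH2Cl2, −78 °C, cold filtration through basic alumina; Sc(OTf)3 (10 mol%)/chiral tris(oxazoline) (12 mol%), 4 Å MS, PhMe/CH2Cl2, −78→−20 °C; then DBU, 23 °C
Reagents that add atoms: none
Why: Proposed new method: catalytic enantiotopic-group-selective intramolecular diazoalkane–ketone ring expansion (Tiffeneau–Demjanov-type 1,2-shift) – the chiral Sc(III) Lewis acid activates the pro-R carbonyl of the prochiral dione, the tethered diazo carbon (C5) adds to it (ring closure helped by the gem-dimethyl group), and the ring-fusion bond C6–C10, antiperiplanar to the C5–N2+ bond of the betaine, migrates with retention at C10 as N2 leaves, which closes ring A, expands the five-membered dione to the six-membered 1,4-dione (ring B) and fixes C10 as S, after which DBU equilibrates C5 (α to the C6 ketone) to the trans-fused 5S isomer; the closest known chemistry is the Sc(OTf)3-catalysed (also enantioselective) homologation of cycloalkanones with non-stabilised diazoalkanes, the fused-selective intramolecular Schmidt reaction of azidoalkyl ketones, and the CBS-type discrimination of the enantiotopic carbonyls of such diones.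

Step 4
Reactants: 7 (5S,10S)-4,4,10-trimethyl-trans-decalin-6,9-dione
Product: 8 (5S,6R,10S)-6-hydroxy-4,4,10-trimethyl-trans-decalin-9-one
Conditions: L-Selectride (1.05 equiv), THF, −78 °C; H2O work-up
Reagents that add atoms: none
Why: Chemo- and diastereoselective bulky-hydride reduction: hydride reaches C6 equatorially from the α face (the β face is blocked by the syn-axial C4β and C10 methyls) to give the axial 6β-alcohol (6R), whereas equatorial attack at C9 is blocked by the adjacent axial C10 methyl.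

Step 5
Reactants: 8 (5S,6R,10S)-6-hydroxy-4,4,10-trimethyl-trans-decalin-9-one
Product: 9 (5S,6R,8R,10S)-6-hydroxy-4,4,8,10-tetramethyl-trans-decalin-9-one
Conditions: LDA (2.2 equiv), THF, −78 °C; MeI (1.1 equiv), −78→−20 °C; then NaOMe (cat.), MeOH, 23 °C
Reagents that add atoms: iodomethane, CI
Why: Regiospecific ketone enolate alkylation (C8 is the only enolisable position of the C9 ketone because C10 is quaternary); base equilibration places the new methyl equatorial (8α, 8R), since the 8β epimer is syn-axial to the C10 methyl.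

Step 6
Reactants: 9 (5S,6R,8R,10S)-6-hydroxy-4,4,8,10-tetramethyl-trans-decalin-9-one
Product: 10 (5S,6R,8R,10S)-4,4,8,10-tetramethyl-9-methylidene-trans-decalin-6-ol
Conditions: Ph3PCH3Br (4 equiv), KOtBu (4 equiv), PhMe, 90 °C
Reagents that add atoms: methyltriphenylphosphonium bromide, C[P+](c1ccccc1)(c1ccccc1)c1ccccc1.[Br-]
Why: Wittig methylenation under forcing KOtBu/toluene conditions suited to hindered ketones; C8 stays at its thermodynamic equatorial configuration.

Step 7
Reactants: 10 (5S,6R,8R,10S)-4,4,8,10-tetramethyl-9-methylidene-trans-decalin-6-ol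
Product: 11 (5S,6R,8R,9R,10S)-4,4,8,10-tetramethyl-trans-decalin-9-spiro-2'-oxiran-6-ol (epoxide oxygen 9α)
Conditions: mCPBA, NaHCO3, CH2Cl2, 0 °C
Reagents that add atoms: 3-chloroperoxybenzoic acid, OOC(=O)c1cccc(Cl)c1
Why: Prilezhaev epoxidation of the exocyclic alkene from the α face, anti to the adjacent axial C10 methyl, sets C9 (9R, oxygen α).

Step 8
Reactants: 11 (5S,6R,8R,9R,10S)-4,4,8,10-tetramethyl-trans-decalin-9-spiro-2'-oxiran-6-ol
Product: 12 (5S,6R,8R,9R,10S)-9-ethenyl-4,4,8,10-tetramethyl-trans-decalin-6,9-diol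
Conditions: Me3S+ I− (5 equiv), n-BuLi (4.8 equiv), THF, −10→23 °C
Reagents that add atoms: trimethylsulfonium iodide, C[S+](C)C.[I-]
Why: Sulfonium-ylide one-carbon homologation of an epoxide to an allylic alcohol: the ylide opens the epoxide at its CH2 terminus (C11) and the β-alkoxy sulfonium eliminates Me2S; the C9–O bond is untouched, so 9R is retained.

Step 9
Reactants: 12 (5S,6R,8R,9R,10S)-9-ethenyl-4,4,8,10-tetramethyl-trans-decalin-6,9-diol; 13 3-bromofuran-2(5H)-one
Product: 15 (5S,6R,8R,9R,10S)-6,9-dihydroxylabd-13-en-16,15-olide, via B-alkyl-9-BBN borane 14 (not isolated)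
Conditions: 9-BBN (3.5 equiv), THF, 23→50 °C; then 13, Pd(dppf)Cl2 (5 mol%), AsPh3 (10 mol%), Cs2CO3, DMF/H2O, 23 °C
Reagents that add atoms: none
Why: Anti-Markovnikov hydroboration followed by B-alkyl Suzuki–Miyaura coupling with the α-bromobutenolide forms C12–C13 and delivers the intact butenolide; no stereocentre is touched.

Step 10
Reactants: 15 (5S,6R,8R,9R,10S)-6,9-dihydroxylabd-13-en-16,15-olide
Product: 16 (5S,6R,8R,9R,10S)-6-acetoxy-9-hydroxylabd-13-en-16,15-olide (CNP0205088.1)
Conditions: Ac2O, DMAP, pyridine, 40 °C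
Reagents that add atoms: acetic anhydride, CC(=O)OC(C)=O
Why: DMAP-catalysed acylation of the secondary 6β-alcohol; the hindered tertiary 9α-alcohol does not react.

**Compound list**
1 | 2-methylcyclopentane-1,3-dione | CC1C(=O)CCC1=O | starting material
2 | 2,2-dimethylpent-4-enal | C=CCC(C)(C)C=O | starting material
3 | (E)-2,2-dimethyl-5-(1-methyl-2,5-dioxocyclopentyl)pent-3-enal | O=CC(C)(C)/C=C/CC1(C)C(=O)CCC1=O | intermediate
4 | 2,2-dimethyl-5-(1-methyl-2,5-dioxocyclopentyl)pentanal | O=CC(C)(C)CCCC1(C)C(=O)CCC1=O | intermediate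
5 | N-TBS hydrazone of 4 (E) | CC(C)(C)[Si](C)(C)N/N=C/C(C)(C)CCCC1(C)C(=O)CCC1=O | intermediate (not isolated)
6 | 2-(5-diazo-4,4-dimethylpentyl)-2-methylcyclopentane-1,3-dione | [N-]=[N+]=CC(C)(C)CCCC1(C)C(=O)CCC1=O | intermediate (not isolated)
7 | (5S,10S)-4,4,10-trimethyl-trans-decalin-6,9-dione (5α-H; 10β-CH3) | O=C1CCC(=O)[C@@]2(C)CCCC(C)(C)[C@H]12 | intermediate
8 | (5S,6R,10S)-6-hydroxy-4,4,10-trimethyl-trans-decalin-9-one (6β-OH) | O[C@@H]1CCC(=O)[C@@]2(C)CCCC(C)(C)[C@H]12 | intermediate
9 | (5S,6R,8R,10S)-6-hydroxy-4,4,8,10-tetramethyl-trans-decalin-9-one (8α-CH3) | O[C@@H]1C[C@@H](C)C(=O)[C@@]2(C)CCCC(C)(C)[C@H]12 | intermediate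
10 | (5S,6R,8R,10S)-4,4,8,10-tetramethyl-9-methylidene-trans-decalin-6-ol | O[C@@H]1C[C@@H](C)C(=C)[C@@]2(C)CCCC(C)(C)[C@H]12 | intermediate
11 | (5S,6R,8R,9R,10S)-4,4,8,10-tetramethyl-trans-decalin-9-spiro-2'-oxiran-6-ol (oxygen 9α) | O[C@@H]1C[C@@H](C)[C@]3(CO3)[C@@]2(C)CCCC(C)(C)[C@H]12 | intermediate
12 | (5S,6R,8R,9R,10S)-9-ethenyl-4,4,8,10-tetramethyl-trans-decalin-6,9-diol (9α-OH) | O[C@@H]1C[C@@H](C)[C@](O)(C=C)[C@@]2(C)CCCC(C)(C)[C@H]12 | intermediate
13 | 3-bromofuran-2(5H)-one | BrC1=CCOC1=O | starting material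
14 | B-{2-[(5S,6R,8R,9R,10S)-6,9-dihydroxy-4,4,8,10-tetramethyl-trans-decalin-9-yl]ethyl}-9-borabicyclo[3.3.1]nonane | O[C@@H]1C[C@@H](C)[C@](O)(CCB3C4CCCC3CCC4)[C@@]2(C)CCCC(C)(C)[C@H]12 | intermediate (not isolated)
15 | (5S,6R,8R,9R,10S)-6,9-dihydroxylabd-13-en-16,15-olide | O[C@@H]1C[C@@H](C)[C@](O)(CCC2=CCOC2=O)[C@@]2(C)CCCC(C)(C)[C@H]12 | intermediate
16 | (5S,6R,8R,9R,10S)-6-acetoxy-9-hydroxylabd-13-en-16,15-olide | CC(=O)O[C@@H]1C[C@@H](C)[C@](O)(CCC2=CCOC2=O)[C@@]2(C)CCCC(C)(C)[C@H]12 | target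

**Total step count:** 10. **Longest linear sequence:** 10 steps (1/2 → 16); 13 is bought.

**Three steps most likely to fail**

Step 3 (the proposed new reaction). Risks: low enantioselectivity, slow addition (the new C5–C6 bond joins two carbons that each sit next to a quaternary centre), and the bridged ketone from migration of C7 or epoxide formation instead of C10 migration. The fallback uses only known reaction types, sets C10 by a known desymmetrisation, and replaces the diazo insertion by a pinacol coupling followed by a semipinacol shift. It sets out from 4. IBX (DMSO, 70 °C) gives the ene-dione 2,2-dimethyl-5-(1-methyl-2,5-dioxocyclopent-3-en-1-yl)pentanal F2. Cu(OTf)2/chiral phosphoramidite-catalysed conjugate addition of Me2Zn desymmetrises it to 5-[(1S,3S)-1,3-dimethyl-2,5-dioxocyclopentyl]-2,2-dimethylpentanal F3, which fixes C10; the C8 epimer ratio is irrelevant because C8 is equilibrated later. SmI2 (THF, t-BuOH, −78 °C) couples the aldehyde with the ring carbonyl remote from the new methyl to give the cis-diol (2S,3aR,4S,8aS)-3a,4-dihydroxy-2,5,5,8a-tetramethyloctahydroazulen-1(2H)-one F4; the minor regioisomer is removed by chromatography. MsCl/Et3N mesylates only the secondary hydroxyl to give (2S,3aR,4S,8aS)-3a-hydroxy-2,5,5,8a-tetramethyl-1-oxodecahydroazulen-4-yl methanesulfonate F5. KOtBu (THF, 0 °C) triggers the semipinacol 1,2-shift of C10, which is antiperiplanar to the mesylate, and DBU equilibration gives (5S,8R,10S)-4,4,8,10-tetramethyl-trans-decalin-6,9-dione F6. L-Selectride reduction of F6 at C6, as in step 4, comes back to the route at 9.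

Step 1. Risks: the 1,3-dione may be too weak a nucleophile for the Pd(II) allylic C–H alkylation, or may O-allylate. The fallback sets out from 2. Pd(OAc)2/bis-sulfoxide/benzoquinone/AcOH allylic C–H acetoxylation gives (E)-4,4-dimethyl-5-oxopent-2-en-1-yl acetate F1. Classical Pd(0) Tsuji–Trost allylation of 1 with F1 (Pd(PPh3)4, Et3N, THF) comes back to the route at 3.

Step 9. Risks: the bromobutenolide is base-sensitive, and transmetalation of the hindered alkylborane bearing two free hydroxyls may be slow. The fallback sets out from 11. Vinylmagnesium bromide/CuI opens the epoxide at C11 to give (5S,6R,8R,9R,10S)-4,4,8,10-tetramethyl-9-(prop-2-en-1-yl)-trans-decalin-6,9-diol F7. Cross-metathesis with α-methylene-γ-butyrolactone (Hoveyda–Grubbs II, CH2Cl2, 40 °C) gives (E)-3-{2-[(5S,6R,8R,9R,10S)-6,9-dihydroxy-4,4,8,10-tetramethyl-trans-decalin-9-yl]ethylidene}dihydrofuran-2(3H)-one F8. RhCl3·3H2O (EtOH, 80 °C) moves the exocyclic double bond into the ring and comes back to the route at 15.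

**Further compounds**
F1 | step 1 | (E)-4,4-dimethyl-5-oxopent-2-en-1-yl acetate | CC(=O)OC/C=C/C(C)(C)C=O
F2 | step 3 | 2,2-dimethyl-5-(1-methyl-2,5-dioxocyclopent-3-en-1-yl)pentanal | O=CC(C)(C)CCCC1(C)C(=O)C=CC1=O
F3 | step 3 | 5-[(1S,3S)-1,3-dimethyl-2,5-dioxocyclopentyl]-2,2-dimethylpentanal | O=C1C[C@H](C)C(=O)[C@@]1(C)CCCC(C)(C)C=O
F4 | step 3 | (2S,3aR,4S,8aS)-3a,4-dihydroxy-2,5,5,8a-tetramethyloctahydroazulen-1(2H)-one | O=C1[C@@H](C)C[C@]2(O)[C@@H](O)C(C)(C)CCC[C@]12C
F5 | step 3 | (2S,3aR,4S,8aS)-3a-hydroxy-2,5,5,8a-tetramethyl-1-oxodecahydroazulen-4-yl methanesulfonate | O=C1[C@@H](C)C[C@]2(O)[C@@H](OS(C)(=O)=O)C(C)(C)CCC[C@]12C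
F6 | step 3 | (5S,8R,10S)-4,4,8,10-tetramethyl-trans-decalin-6,9-dione | O=C1C[C@@H](C)C(=O)[C@@]2(C)CCCC(C)(C)[C@H]12
F7 | step 9 | (5S,6R,8R,9R,10S)-4,4,8,10-tetramethyl-9-(prop-2-en-1-yl)-trans-decalin-6,9-diol | O[C@@H]1C[C@@H](C)[C@](O)(CC=C)[C@@]2(C)CCCC(C)(C)[C@H]12
F8 | step 9 | (E)-3-{2-[(5S,6R,8R,9R,10S)-6,9-dihydroxy-4,4,8,10-tetramethyl-trans-decalin-9-yl]ethylidene}dihydrofuran-2(3H)-one | O[C@@H]1C[C@@H](C)[C@](O)(C/C=C2\CCOC2=O)[C@@]2(C)CCCC(C)(C)[C@H]12
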